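**Plan**

- Feature and main cut: ring A (the 2,4-disubstituted furan) and ring B (the 3-substituted furan) are joined by one CH2. The four carbons of each furan are a 1,3-diene at a lower oxidation level and each ring oxygen can come from O2. All four furan C–O bonds are therefore cut back to an open-chain skipped tetraene whose doubly allylic CH2 becomes the inter-ring methylene.
- Other cuts: the exocyclic C5=C1' bond of the tetronic acid (aldol condensation); the C8'–C9' bond next to ring A (furylmethyl sulfone alkylation); the C5'–C6' bond at the trisubstituted alkene (B-alkyl Suzuki coupling); the C2'–C3' bond at the stereocentre (auxiliary-controlled allylation); in the tetraene, the CH2–CH= bond between the dienes and the ene–yne bond.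
- Forward order: enyne, then tetraene, then both furan rings in one flask, then the furylmethyl sulfone. Separately, the C10 side chain with its stereocentre and Z alkene is made. The two are joined, desulfonylated and oxidised to the aldehyde, and the tetronate ring is attached and unmasked last.
- Stereochemistry: C2' (S) comes from an Evans allylation with the (R)-4-benzyl auxiliary. The 6'Z alkene comes from directed anti-hydroalumination/iodination of but-2-yn-1-ol and is carried with retention through the Suzuki coupling and an SN2 alkylation. The 5Z ylidene comes from a thermodynamically controlled E1cB elimination.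

Key step: step 6

Remark on the chemistry: the open-chain and lactol intermediates of the key step are drawn for proton removal at the ring O–CH2 of each peroxide (the other direction leads to the same furans), and 3-methyltetronic acid is taken as a catalogue compound.

**Route**

Step 1
Reactants: 1 3-methyl-2,5-dihydrothiophene 1,1-dioxide (3-methyl-3-sulfolene)
Product: 2 3-(bromomethyl)-2,5-dihydrothiophene 1,1-dioxide
Conditions: NBS, (PhCO2)2 (cat.), CHCl3, reflux
Reagents that add atoms: N-bromosuccinimide, O=C1CCC(=O)N1Br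
Why: Wohl–Ziegler radical bromination selects the allylic methyl group because the ring CH2 groups are deactivated by the adjacent sulfone.

Step 2
Reactants: 2 3-(bromomethyl)-2,5-dihydrothiophene 1,1-dioxide
Product: 3 2-(bromomethyl)buta-1,3-diene
Conditions: neat, 170 °C, reduced pressure, distilled into a −78 °C receiver holding a trace of hydroquinone
Reagents that add atoms: none
Why: Thermal cheletropic extrusion of SO2 from the 3-sulfolene unmasks the 1,3-diene, which is distilled out of the hot zone as it forms and kept cold to avoid dimerisation.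

Step 3
Reactants: 4 2-bromoprop-2-en-1-ol
Product: 5 [(2-bromoprop-2-en-1-yl)oxy](tert-butyl)dimethylsilane
Conditions: TBSCl, imidazole, CH2Cl2, 0 °C to rt
Reagents that add atoms: tert-butyldimethylsilyl chloride, CC(C)(C)[Si](C)(C)Cl
Why: Routine silylation of a primary alcohol with imidazole as base gives an ether that tolerates the organometallic, oxidative and basic steps up to the bisfuran.

Step 4
Reactants: 5 [(2-bromoprop-2-en-1-yl)oxy](tert-butyl)dimethylsilane; 6 ethynylmagnesium bromide
Product: 8 tert-butyldimethyl[(2-methylidenebut-3-yn-1-yl)oxy]silane, via ethynylzinc bromide 7 (not isolated)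
Conditions: 6 (0.5 M in THF), ZnBr2, THF, 0 °C; then 5, Pd(PPh3)4 (3 mol %), rt
Reagents that add atoms: none
Why: Negishi coupling of an ethynylzinc halide with an alkenyl bromide delivers the terminal enyne directly, since the zinc acetylide transfers cleanly without a second coupling at the free C–H end.

Step 5
Reactants: 8 tert-butyldimethyl[(2-methylidenebut-3-yn-1-yl)oxy]silane; 3 2-(bromomethyl)buta-1,3-diene
Product: 10 tert-butyldimethyl{[(3E)-2,6-dimethylideneocta-3,7-dien-1-yl]oxy}silane, via dienylzirconocene chloride 9 (not isolated)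
Conditions: Cp2Zr(H)Cl, THF, rt; then 3, CuCl (10 mol %), 0 °C to rt
Reagents that add atoms: none
Why: Hydrozirconation adds Zr–H syn across the terminal alkyne (much faster than across the 1,1-disubstituted alkene) to give the (E)-dienylzirconocene, and copper-catalysed allylation with the allylic bromide forms the skipped CH2–CH= bond, SN2 and SN2' attack on 3 giving the same product because its allyl unit is symmetric about the central carbon.

Step 6
Reactants: 10 tert-butyldimethyl{[(3E)-2,6-dimethylideneocta-3,7-dien-1-yl]oxy}silane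
Product: 14 tert-butyl{[5-(furan-3-ylmethyl)furan-3-yl]methoxy}dimethylsilane, via bis-endoperoxide 11 (not isolated), via bis-hydroxyenal 12 (not isolated), via bis-lactol 13 (not isolated)
Conditions: O2, tetraphenylporphyrin (1 mol %), CH2Cl2, white LEDs, −20 °C; Ar purge; Et3N (1.0 equiv), 0 °C to rt; then camphorsulfonic acid (1.3 equiv), 4 Å molecular sieves, 0 °C
Reagents that add atoms: dioxygen (excited to singlet oxygen by the sensitiser), O=O
Why: Dye-sensitised singlet oxygen adds suprafacially across the termini of each s-cis 1,3-diene in a [4+2] cycloaddition, closing the two six-membered 3,6-dihydro-1,2-dioxine rings of 11; Et3N then removes a proton next to each O–O bond (Kornblum–DeLaMare rearrangement) to give the cis-4-hydroxy-enals of 12, whose hydroxyl groups close onto the cis-held aldehydes by 5-exo-trig lactolisation (13), and acid-catalysed loss of water aromatises ring A and ring B. The closest known reaction type is the photooxygenation of 2-alkyl- and 1,3-disubstituted buta-1,3-dienes to dihydrodioxines followed by their base- and acid-mediated conversion into 3-substituted and 2,4-disubstituted furans, here run on two dienes of one molecule. No stereocentre is created in 14, because the sp3 centres of 11 to 13 are lost on aromatisation, and either direction of peroxide cleavage ends in the same furan. The selectivity needed is [4+2] addition over the ene reaction at the doubly allylic CH2 and at CH2OSi, and the substrate secures it by offering only 1,1- and (E)-1,2-disubstituted alkenes (poor ene partners), no trisubstituted alkene, and two dienes that reach the s-cis form without strain. Oxygen is purged before base is added, so the electron-rich furans never meet singlet oxygen.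

Step 7
Reactants: 14 tert-butyl{[5-(furan-3-ylmethyl)furan-3-yl]methoxy}dimethylsilane
Product: 15 [5-(furan-3-ylmethyl)furan-3-yl]methanol
Conditions: n-Bu4NF, THF, 0 °C
Reagents that add atoms: none
Why: Fluoride-induced cleavage of the Si–O bond is neutral enough for the acid-sensitive bis-furyl methane.

Step 8
Reactants: 15 [5-(furan-3-ylmethyl)furan-3-yl]methanol
Product: 16 4-(bromomethyl)-2-(furan-3-ylmethyl)furan
Conditions: CBr4, PPh3, CH2Cl2, 0 °C; used without storage
Reagents that add atoms: carbon tetrabromide, BrC(Br)(Br)Br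
Why: Appel bromination converts the furylmethyl alcohol under near-neutral conditions by SN2 displacement of the oxyphosphonium group, and the labile bromide is used at once.

Step 9
Reactants: 16 4-(bromomethyl)-2-(furan-3-ylmethyl)furan
Product: 17 2-(furan-3-ylmethyl)-4-[(phenylsulfonyl)methyl]furan
Conditions: PhSO2Na, DMF, rt
Reagents that add atoms: sodium benzenesulfinate, [Na+].[O-]S(=O)c1ccccc1
Why: S-alkylation of the ambident sulfinate anion in a dipolar aprotic solvent (SN2 at the activated furylmethyl carbon) gives the sulfone that acidifies this CH2 for the fragment union.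

Step 10
Reactants: 18 (R)-4-benzyl-3-propionyloxazolidin-2-one; 19 allyl iodide
Product: 20 (R)-4-benzyl-3-[(S)-2-methylpent-4-enoyl]oxazolidin-2-one
Conditions: NaN(SiMe3)2, THF, −78 °C; then 19, −78 to −45 °C
Reagents that add atoms: none
Why: Evans alkylation, in which the chelated (Z)-sodium enolate is allylated on the face opposite the benzyl group, so that the (R)-auxiliary sets the (S) configuration of the methyl-bearing carbon.

Step 11
Reactants: 20 (R)-4-benzyl-3-[(S)-2-methylpent-4-enoyl]oxazolidin-2-one
Product: 21 (S)-2-methylpent-4-en-1-ol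
Conditions: LiBH4, THF, 0 °C to rt; aq. NaOH
Reagents that add atoms: none
Why: Hydride attacks the more electrophilic exocyclic imide carbonyl (reductive removal of the auxiliary), releasing the primary alcohol without touching the stereocentre and returning the oxazolidinone.

Step 12
Reactants: 21 (S)-2-methylpent-4-en-1-ol
Product: 22 tert-butyldimethyl{[(2S)-2-methylpent-4-en-1-yl]oxy}silane
Conditions: TBSCl, imidazole, CH2Cl2, 0 °C to rt
Reagents that add atoms: tert-butyldimethylsilyl chloride, CC(C)(C)[Si](C)(C)Cl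
Why: Routine silylation protects the primary alcohol through the coupling, bromination, carbanion and amalgam steps.

Step 13
Reactants: 23 but-2-yn-1-ol
Product: 24 (2Z)-3-iodobut-2-en-1-ol
Conditions: NaAlH2(OCH2CH2OMe)2, THF, 0 °C to rt; then I2, −78 to 0 °C
Reagents that add atoms: iodine, II
Why: Hydroxyl-directed anti-hydroalumination places aluminium on C3 cis to the CH2O group and iodinolysis with retention gives the (Z)-3-iodoalkenol that fixes the geometry of the later trisubstituted alkene.

Step 14
Reactants: 22 tert-butyldimethyl{[(2S)-2-methylpent-4-en-1-yl]oxy}silane; 24 (2Z)-3-iodobut-2-en-1-ol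
Product: 26 (2Z,7S)-8-{[tert-butyl(dimethyl)silyl]oxy}-3,7-dimethyloct-2-en-1-ol, via B-alkyl-9-BBN 25 (not isolated)
Conditions: 9-BBN-H, THF, rt; then 24, PdCl2(dppf) (5 mol %), AsPh3 (5 mol %), Cs2CO3, DMF/H2O, rt
Reagents that add atoms: none
Why: Anti-Markovnikov hydroboration of the terminal alkene followed by B-alkyl Suzuki–Miyaura coupling joins sp3 to sp2 carbon with retention of the Z geometry of the alkenyl iodide, the stereocentre being remote and untouched.

Step 15
Reactants: 26 (2Z,7S)-8-{[tert-butyl(dimethyl)silyl]oxy}-3,7-dimethyloct-2-en-1-ol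
Product: 27 {[(2S,6Z)-8-bromo-2,6-dimethyloct-6-en-1-yl]oxy}(tert-butyl)dimethylsilane
Conditions: CBr4, PPh3, CH2Cl2, 0 °C
Reagents that add atoms: carbon tetrabromide, BrC(Br)(Br)Br
Why: Appel bromination of the primary allylic alcohol proceeds by SN2 at carbon under neutral conditions, which keeps the Z alkene and the silyl ether intact.

Step 16
Reactants: 17 2-(furan-3-ylmethyl)-4-[(phenylsulfonyl)methyl]furan; 27 {[(2S,6Z)-8-bromo-2,6-dimethyloct-6-en-1-yl]oxy}(tert-butyl)dimethylsilane
Product: 28 tert-butyl{[(2S,6Z)-9-[5-(furan-3-ylmethyl)furan-3-yl]-2,6-dimethyl-9-(phenylsulfonyl)non-6-en-1-yl]oxy}dimethylsilane (both epimers at C9)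
Conditions: n-BuLi, THF, −78 °C; then 27, −78 to −20 °C
Reagents that add atoms: none
Why: The sulfone-stabilised furylmethyl carbanion, formed selectively because this CH2 is far more acidic than the bis-furyl CH2 or any furan C–H, displaces the primary allylic bromide by SN2 with retention of the Z alkene, and the new sulfone-bearing centre is of no consequence because it is removed next.

Step 17
Reactants: 28 tert-butyl{[(2S,6Z)-9-[5-(furan-3-ylmethyl)furan-3-yl]-2,6-dimethyl-9-(phenylsulfonyl)non-6-en-1-yl]oxy}dimethylsilane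
Product: 29 tert-butyl{[(2S,6Z)-9-[5-(furan-3-ylmethyl)furan-3-yl]-2,6-dimethylnon-6-en-1-yl]oxy}dimethylsilane
Conditions: Na(Hg) (6% Na), Na2HPO4, MeOH/THF, −20 °C
Reagents that add atoms: none
Why: Reductive desulfonylation by electron transfer from sodium amalgam cleaves the furylmethyl C–S bond, and since the sulfone is homoallylic and not allylic, the alkene can neither migrate nor isomerise.

Step 18
Reactants: 29 tert-butyl{[(2S,6Z)-9-[5-(furan-3-ylmethyl)furan-3-yl]-2,6-dimethylnon-6-en-1-yl]oxy}dimethylsilane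
Product: 30 (2S,6Z)-9-[5-(furan-3-ylmethyl)furan-3-yl]-2,6-dimethylnon-6-en-1-ol
Conditions: n-Bu4NF, THF, 0 °C to rt
Reagents that add atoms: none
Why: Fluoride removes the silyl ether without acid, sparing the furans and the Z alkene.

Step 19
Reactants: 30 (2S,6Z)-9-[5-(furan-3-ylmethyl)furan-3-yl]-2,6-dimethylnon-6-en-1-ol
Product: 31 (2S,6Z)-9-[5-(furan-3-ylmethyl)furan-3-yl]-2,6-dimethylnon-6-enal
Conditions: Dess–Martin periodinane, pyridine, CH2Cl2, 0 °C; used directly
Reagents that add atoms: none
Why: Dess–Martin oxidation under buffered, non-enolising conditions gives the α-methyl aldehyde without epimerisation, and it is used directly.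

Step 20
Reactants: 32 4-hydroxy-3-methylfuran-2(5H)-one (3-methyltetronic acid)
Product: 33 4-methoxy-3-methylfuran-2(5H)-one
Conditions: Me2SO4, K2CO3, acetone, reflux
Reagents that add atoms: dimethyl sulfate, COS(=O)(=O)OC
Why: O-Methylation of the vinylogous acid with a hard electrophile gives the 4-methoxy butenolide, which masks the acidic enol and directs later deprotonation to C5.

Step 21
Reactants: 33 4-methoxy-3-methylfuran-2(5H)-one; 31 (2S,6Z)-9-[5-(furan-3-ylmethyl)furan-3-yl]-2,6-dimethylnon-6-enal
Product: 34 5-{(2S,6Z)-9-[5-(furan-3-ylmethyl)furan-3-yl]-1-hydroxy-2,6-dimethylnon-6-en-1-yl}-4-methoxy-3-methylfuran-2(5H)-one (diastereomers at C5 and C1')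
Conditions: LiN(i-Pr)2, THF, −78 °C, 33; then 31, −78 °C; AcOH quench at −78 °C
Reagents that add atoms: none
Why: Kinetic deprotonation at C5 (the γ position of the vinylogous ester) and aldol addition at −78 °C, too cold for enolisation of the aldehyde's α-stereocentre, join the tetronate to the chain, the two new sp3 centres being removed in the next step.

Step 22
Reactants: 34 5-{(2S,6Z)-9-[5-(furan-3-ylmethyl)furan-3-yl]-1-hydroxy-2,6-dimethylnon-6-en-1-yl}-4-methoxy-3-methylfuran-2(5H)-one
Product: 36 (5Z)-5-{(2S,6Z)-9-[5-(furan-3-ylmethyl)furan-3-yl]-2,6-dimethylnon-6-en-1-ylidene}-4-methoxy-3-methylfuran-2(5H)-one, via mesylate 35 (not isolated)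
Conditions: MsCl, Et3N, CH2Cl2, 0 °C; then DBU, rt
Reagents that add atoms: none
Why: Mesylation followed by E1cB elimination through the C5 carbanion gives the conjugated 5-ylidene butenolide, with the Z isomer favoured because in the E isomer the chain would clash with the 4-methoxy group.

Step 23
Reactants: 36 (5Z)-5-{(2S,6Z)-9-[5-(furan-3-ylmethyl)furan-3-yl]-2,6-dimethylnon-6-en-1-ylidene}-4-methoxy-3-methylfuran-2(5H)-one
Product: 37 (5Z)-5-{(2S,6Z)-9-[5-(furan-3-ylmethyl)furan-3-yl]-2,6-dimethylnon-6-en-1-ylidene}-4-hydroxy-3-methylfuran-2(5H)-one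
Conditions: n-PrSH, n-BuLi, HMPA, 0 °C (gives n-PrSLi); then 36, rt; cold 0.5 M HCl to pH 3
Reagents that add atoms: none
Why: SN2 dealkylation of the vinylogous methyl ester by a soft thiolate (the tetronate anion being a good leaving group) frees the tetronic acid without acid or oxidant during the reaction, so furans, alkenes and the stereocentre are untouched.

**Compound list**

1 | 3-methyl-2,5-dihydrothiophene 1,1-dioxide | CC1=CCS(=O)(=O)C1 | starting material
2 | 3-(bromomethyl)-2,5-dihydrothiophene 1,1-dioxide | BrCC1=CCS(=O)(=O)C1 | intermediate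
3 | 2-(bromomethyl)buta-1,3-diene | C=CC(=C)CBr | intermediate
4 | 2-bromoprop-2-en-1-ol | OCC(Br)=C | starting material
5 | [(2-bromoprop-2-en-1-yl)oxy](tert-butyl)dimethylsilane | C=C(Br)CO[Si](C)(C)C(C)(C)C | intermediate
6 | ethynylmagnesium bromide | C#C[Mg]Br | starting material
7 | ethynylzinc bromide | C#C[Zn]Br | intermediate
8 | tert-butyldimethyl[(2-methylidenebut-3-yn-1-yl)oxy]silane | C=C(CO[Si](C)(C)C(C)(C)C)C#C | intermediate
9 | chloridobis(cyclopentadienyl)[(1E)-3-({[tert-butyl(dimethyl)silyl]oxy}methyl)buta-1,3-dien-1-yl]zirconium | C=C(CO[Si](C)(C)C(C)(C)C)/C=C/[Zr](Cl)(C1C=CC=C1)C1C=CC=C1 | intermediate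
10 | tert-butyldimethyl{[(3E)-2,6-dimethylideneocta-3,7-dien-1-yl]oxy}silane | C=C(CO[Si](C)(C)C(C)(C)C)/C=C/CC(=C)C=C | intermediate
11 | tert-butyl({6-[(3,6-dihydro-1,2-dioxin-4-yl)methyl]-3,6-dihydro-1,2-dioxin-4-yl}methoxy)dimethylsilane (bis-endoperoxide, racemic) | CC(C)(C)[Si](C)(C)OCC1=CC(CC2=CCOOC2)OOC1 | intermediate
12 | (2Z,6Z)-2-({[tert-butyl(dimethyl)silyl]oxy}methyl)-4-hydroxy-6-(hydroxymethyl)octa-2,6-dienedial (bis-hydroxyenal, racemic) | O=C/C(CO[Si](C)(C)C(C)(C)C)=C\C(O)C/C(CO)=C/C=O | intermediate
13 | 3-({[tert-butyl(dimethyl)silyl]oxy}methyl)-5-[(5-hydroxy-2,5-dihydrofuran-3-yl)methyl]-2,5-dihydrofuran-2-ol (bis-lactol, diastereomer mixture) | CC(C)(C)[Si](C)(C)OCC1=CC(CC2=CC(O)OC2)OC1O | intermediate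
14 | tert-butyl{[5-(furan-3-ylmethyl)furan-3-yl]methoxy}dimethylsilane | CC(C)(C)[Si](C)(C)OCc1coc(Cc2ccoc2)c1 | intermediate
15 | [5-(furan-3-ylmethyl)furan-3-yl]methanol | OCc1coc(Cc2ccoc2)c1 | intermediate
16 | 4-(bromomethyl)-2-(furan-3-ylmethyl)furan | BrCc1coc(Cc2ccoc2)c1 | intermediate
17 | 2-(furan-3-ylmethyl)-4-[(phenylsulfonyl)methyl]furan | O=S(=O)(Cc1coc(Cc2ccoc2)c1)c1ccccc1 | intermediate
18 | (R)-4-benzyl-3-propionyloxazolidin-2-one | CCC(=O)N1[C@H](Cc2ccccc2)COC1=O | starting material
19 | allyl iodide | C=CCI | starting material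
20 | (R)-4-benzyl-3-[(S)-2-methylpent-4-enoyl]oxazolidin-2-one | C=CC[C@H](C)C(=O)N1[C@H](Cc2ccccc2)COC1=O | intermediate
21 | (S)-2-methylpent-4-en-1-ol | OC[C@@H](C)CC=C | intermediate
22 | tert-butyldimethyl{[(2S)-2-methylpent-4-en-1-yl]oxy}silane | CC(C)(C)[Si](C)(C)OC[C@@H](C)CC=C | intermediate
23 | but-2-yn-1-ol | CC#CCO | starting material
24 | (2Z)-3-iodobut-2-en-1-ol | C/C(I)=C/CO | intermediate
25 | 9-[(4S)-5-{[tert-butyl(dimethyl)silyl]oxy}-4-methylpentyl]-9-borabicyclo[3.3.1]nonane | CC(C)(C)[Si](C)(C)OC[C@@H](C)CCCB1C2CCCC1CCC2 | intermediate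
26 | (2Z,7S)-8-{[tert-butyl(dimethyl)silyl]oxy}-3,7-dimethyloct-2-en-1-ol | CC(C)(C)[Si](C)(C)OC[C@@H](C)CCC/C(C)=C\CO | intermediate
27 | {[(2S,6Z)-8-bromo-2,6-dimethyloct-6-en-1-yl]oxy}(tert-butyl)dimethylsilane | CC(C)(C)[Si](C)(C)OC[C@@H](C)CCC/C(C)=C\CBr | intermediate
28 | tert-butyl{[(2S,6Z)-9-[5-(furan-3-ylmethyl)furan-3-yl]-2,6-dimethyl-9-(phenylsulfonyl)non-6-en-1-yl]oxy}dimethylsilane (epimers at C9) | CC(C)(C)[Si](C)(C)OC[C@@H](C)CCC/C(C)=C\CC(c1coc(Cc2ccoc2)c1)S(=O)(=O)c1ccccc1 | intermediate
29 | tert-butyl{[(2S,6Z)-9-[5-(furan-3-ylmethyl)furan-3-yl]-2,6-dimethylnon-6-en-1-yl]oxy}dimethylsilane | CC(C)(C)[Si](C)(C)OC[C@@H](C)CCC/C(C)=C\CCc1coc(Cc2ccoc2)c1 | intermediate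
30 | (2S,6Z)-9-[5-(furan-3-ylmethyl)furan-3-yl]-2,6-dimethylnon-6-en-1-ol | OC[C@@H](C)CCC/C(C)=C\CCc1coc(Cc2ccoc2)c1 | intermediate
31 | (2S,6Z)-9-[5-(furan-3-ylmethyl)furan-3-yl]-2,6-dimethylnon-6-enal | O=C[C@@H](C)CCC/C(C)=C\CCc1coc(Cc2ccoc2)c1 | intermediate
32 | 4-hydroxy-3-methylfuran-2(5H)-one (3-methyltetronic acid) | CC1=C(O)COC1=O | starting material
33 | 4-methoxy-3-methylfuran-2(5H)-one | COC1=C(C)C(=O)OC1 | intermediate
34 | 5-{(2S,6Z)-9-[5-(furan-3-ylmethyl)furan-3-yl]-1-hydroxy-2,6-dimethylnon-6-en-1-yl}-4-methoxy-3-methylfuran-2(5H)-one (diastereomers at C5 and C1') | COC1=C(C)C(=O)OC1C(O)[C@@H](C)CCC/C(C)=C\CCc1coc(Cc2ccoc2)c1 | intermediate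
35 | (2S,6Z)-9-[5-(furan-3-ylmethyl)furan-3-yl]-1-(3-methoxy-4-methyl-5-oxo-2,5-dihydrofuran-2-yl)-2,6-dimethylnon-6-en-1-yl methanesulfonate (diastereomers) | COC1=C(C)C(=O)OC1C(OS(C)(=O)=O)[C@@H](C)CCC/C(C)=C\CCc1coc(Cc2ccoc2)c1 | intermediate
36 | (5Z)-5-{(2S,6Z)-9-[5-(furan-3-ylmethyl)furan-3-yl]-2,6-dimethylnon-6-en-1-ylidene}-4-methoxy-3-methylfuran-2(5H)-one | CC1=C(OC)/C(=C/[C@@H](C)CCC/C(C)=C\CCc2coc(Cc3ccoc3)c2)OC1=O | intermediate
37 | (5Z)-5-{(2S,6Z)-9-[5-(furan-3-ylmethyl)furan-3-yl]-2,6-dimethylnon-6-en-1-ylidene}-4-hydroxy-3-methylfuran-2(5H)-one | CC1=C(O)/C(=C/[C@@H](C)CCC/C(C)=C\CCc2coc(Cc3ccoc3)c2)OC1=O | target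

**Totals**

Total step count: 23.
Longest linear sequence: 14 steps (steps 3 to 9, 16 to 19 and 21 to 23).

**Steps most likely to fail**

Step 6. Hydrogen abstraction by singlet oxygen (ene oxidation) at the doubly allylic CH2 or beside the silyl ether may compete with the slow [4+2] addition to open-chain dienes, and the second cycloaddition may lag behind the first so that half-oxidised material degrades. The fallback gives up oxidative ring formation and builds ring A by cycloisomerisation onto a ready-made ring B. It sets out from enyne 8. Epoxidation of its 1,1-disubstituted alkene with mCPBA in CH2Cl2 should give tert-butyl[(2-ethynyloxiran-2-yl)methoxy]dimethylsilane F1. Copper-catalysed coupling of the terminal alkyne with commercial 3-(bromomethyl)furan (CuCl cat., Cs2CO3, NaI, DMF) should give tert-butyl({2-[3-(furan-3-yl)prop-1-yn-1-yl]oxiran-2-yl}methoxy)dimethylsilane F2. AuCl3 (5 mol %) in MeCN then isomerises the alkynyl oxirane to the 2,4-disubstituted furan, and the route is rejoined at 14.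

Step 5. Diels–Alder dimerisation or polymerisation of bromodiene 3 during the coupling, over-addition of the zirconium hydride to the 1,1-disubstituted alkene, or sluggish transfer of the dienyl group from zirconium to copper may erode the union. The fallback changes to a boron/palladium coupling. It sets out from enyne 8. Hydroboration with pinacolborane catalysed by dicyclohexylborane should give tert-butyldimethyl{[(3E)-2-methylidene-4-(4,4,5,5-tetramethyl-1,3,2-dioxaborolan-2-yl)but-3-en-1-yl]oxy}silane F3. This is coupled with 3 under Pd(PPh3)4 and aqueous K3PO4 in THF (Suzuki–Miyaura allylation, whose allylpalladium intermediate is symmetric so only one constitution can form), and the route is rejoined at tetraene 10.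

Step 23. Reversible conjugate addition of the thiolate to the ylidene butenolide with erosion of the 5Z geometry, or opening of the lactone, may compete with clean O-dealkylation. The fallback carries the tetronate oxygen as an allyl ether that leaves under neutral palladium catalysis. It sets out from 3-methyltetronic acid 32 and aldehyde 31. Mitsunobu alkylation of 32 with allyl alcohol (PPh3, diisopropyl azodicarboxylate, THF) should give 3-methyl-4-(prop-2-en-1-yloxy)furan-2(5H)-one F4. Lithiation with LiN(i-Pr)2 and aldol addition to 31 at −78 °C should give 5-{(2S,6Z)-9-[5-(furan-3-ylmethyl)furan-3-yl]-1-hydroxy-2,6-dimethylnon-6-en-1-yl}-3-methyl-4-(prop-2-en-1-yloxy)furan-2(5H)-one F5. Mesylation (MsCl, Et3N) to the corresponding methanesulfonate F6 and elimination with DBU should give (5Z)-5-{(2S,6Z)-9-[5-(furan-3-ylmethyl)furan-3-yl]-2,6-dimethylnon-6-en-1-ylidene}-3-methyl-4-(prop-2-en-1-yloxy)furan-2(5H)-one F7. Pd(PPh3)4 with morpholine as allyl acceptor in THF then frees the tetronic acid, arriving at 37.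

**Further compounds**

F1 | step 6 | tert-butyl[(2-ethynyloxiran-2-yl)methoxy]dimethylsilane | C#CC1(CO[Si](C)(C)C(C)(C)C)CO1
F2 | step 6 | tert-butyl({2-[3-(furan-3-yl)prop-1-yn-1-yl]oxiran-2-yl}methoxy)dimethylsilane | CC(C)(C)[Si](C)(C)OCC1(C#CCc2ccoc2)CO1
F3 | step 5 | tert-butyldimethyl{[(3E)-2-methylidene-4-(4,4,5,5-tetramethyl-1,3,2-dioxaborolan-2-yl)but-3-en-1-yl]oxy}silane | C=C(CO[Si](C)(C)C(C)(C)C)/C=C/B1OC(C)(C)C(C)(C)O1
F4 | step 23 | 3-methyl-4-(prop-2-en-1-yloxy)furan-2(5H)-one | C=CCOC1=C(C)C(=O)OC1
F5 | step 23 | 5-{(2S,6Z)-9-[5-(furan-3-ylmethyl)furan-3-yl]-1-hydroxy-2,6-dimethylnon-6-en-1-yl}-3-methyl-4-(prop-2-en-1-yloxy)furan-2(5H)-one | C=CCOC1=C(C)C(=O)OC1C(O)[C@@H](C)CCC/C(C)=C\CCc1coc(Cc2ccoc2)c1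
F6 | step 23 | (2S,6Z)-9-[5-(furan-3-ylmethyl)furan-3-yl]-2,6-dimethyl-1-[4-methyl-5-oxo-3-(prop-2-en-1-yloxy)-2,5-dihydrofuran-2-yl]non-6-en-1-yl methanesulfonate | C=CCOC1=C(C)C(=O)OC1C(OS(C)(=O)=O)[C@@H](C)CCC/C(C)=C\CCc1coc(Cc2ccoc2)c1
F7 | step 23 | (5Z)-5-{(2S,6Z)-9-[5-(furan-3-ylmethyl)furan-3-yl]-2,6-dimethylnon-6-en-1-ylidene}-3-methyl-4-(prop-2-en-1-yloxy)furan-2(5H)-one | CC1=C(OCC=C)/C(=C/[C@@H](C)CCC/C(C)=C\CCc2coc(Cc3ccoc3)c2)OC1=O
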